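**Strategy.** Fragransin B1 is a meso tetrahydrofuran, so only relative configuration matters. The ring (O1, C2–C5) is traced back to the flat 2,5-diaryl-3,4-dimethylfuran. One syn hydrogenation then sets the cis C3/C4 methyl pair, and acid equilibration of the benzylic C2 and C5 gives the trans,cis,trans isomer. The furan is assembled in one catalytic [3+2] cascade from two pieces made from the same aldehyde. The β-alkenyl C–H of an aryl tiglyl ketone O-methyl oxime (C2–C3–C4) adds to the C=O of O-benzyl syringaldehyde (bond C4–C5). The new hydroxyl closes on the oxime carbon (bond O1–C2) with loss of methoxyamine. The step exploits the mirror symmetry of the ring about O1.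

Key step: step 3

Assumption: compounds 1 and 2 are bought; because the target is meso, racemic and achiral intermediates suffice.

Step 1
Reactants: 1 4-(benzyloxy)-3,5-dimethoxybenzaldehyde; 2 (E)-2-bromobut-2-ene
Product: 4 (E)-1-[4-(benzyloxy)-3,5-dimethoxyphenyl]-2-methylbut-2-en-1-ol (racemic), via (Z)-but-2-en-2-yllithium 3 (not isolated)
Conditions: 2, t-BuLi (2 equiv), Et2O, −78 °C; then 1 in THF, −78 to 0 °C; H2O
Reagents that add atoms: none
Why: Bromine–lithium exchange should keep the alkene geometry, and 1,2-addition of the alkenyllithium to the aldehyde (organolithium carbonyl addition) should give the allylic alcohol, whose racemic carbinol centre is removed in step 2.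

Step 2
Reactants: 4 (E)-1-[4-(benzyloxy)-3,5-dimethoxyphenyl]-2-methylbut-2-en-1-ol
Product: 6 (2E)-1-[4-(benzyloxy)-3,5-dimethoxyphenyl]-2-methylbut-2-en-1-one O-methyl oxime (both C=N isomers), via aryl tiglyl ketone 5 (not isolated)
Conditions: MnO2 (10 equiv), CH2Cl2, rt; filter, evaporate; then MeONH2·HCl, pyridine, EtOH, 60 °C
Reagents that add atoms: O-methylhydroxylamine hydrochloride, CON.Cl
Why: MnO2 oxidation of the benzylic-allylic alcohol followed by oxime ether condensation should occur at the carbonyl carbon, because the α,β-disubstituted alkene is a poor conjugate acceptor; the alkene geometry is untouched and the C=N isomers interconvert under the acidic conditions of step 3.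

Step 3
Reactants: 6 (2E)-1-[4-(benzyloxy)-3,5-dimethoxyphenyl]-2-methylbut-2-en-1-one O-methyl oxime; 1 4-(benzyloxy)-3,5-dimethoxybenzaldehyde
Product: 9 2,5-bis[4-(benzyloxy)-3,5-dimethoxyphenyl]-3,4-dimethylfuran, via hydroxy oxime ether 7 (not isolated), via methoxyamino dihydrofuran 8 (not isolated)
Conditions: [Cp*RhCl2]2 (5 mol%), AgSbF6 (20 mol%), AcOH (20 mol%), 1 (2 equiv), 1,2-dichloroethane, 80 °C
Reagents that add atoms: none
Why: The cationic Cp*Rh catalyst (trivalent rhodium) binds the oxime nitrogen of 6 and cleaves, by carboxylate-assisted concerted metalation–deprotonation, the single β-alkenyl C–H that the (E)-geometry holds syn to the C=N group, giving a five-membered rhodacycle whose alkenyl–Rh bond adds to the aldehyde carbon of 1 (bond C4–C5) to give 7 after protonolysis. The hydroxyl of 7, held cis to the oxime by the (Z)-alkene, then adds to the C=N carbon in a 5-exo-trig closure (bond O1–C2) to give 8, and loss of O-methylhydroxylamine with aromatisation gives furan 9; this irreversible end should make the otherwise reversible aldehyde insertion productive. The closest known reaction type is the rhodium- or cobalt-catalysed (both trivalent) addition of alkenyl C–H bonds of α,β-unsaturated oxime ethers to aldehydes with cyclative capture to furans. No stereocentre remains in 9 (the carbinol and aminal centres of 7 and 8 are erased), so all four are left to steps 4 and 5. The selectivity needed is alkenyl over aryl C–H activation: both ortho C–H bonds of the aryl ring are flanked by a methoxy group and are hindered toward the bulky Cp*Rh, and only the oxime isomer whose nitrogen lone pair faces the alkenyl arm is productive while the isomers interconvert.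

Step 4
Reactants: 9 2,5-bis[4-(benzyloxy)-3,5-dimethoxyphenyl]-3,4-dimethylfuran
Product: 11 all-cis (2S,3R,4S,5R)-2,5-bis(4-hydroxy-3,5-dimethoxyphenyl)-3,4-dimethyltetrahydrofuran (meso), via furan bisphenol 10 (not isolated)
Conditions: H2 (10 bar), 10% Pd/C, EtOAc–EtOH, 40 °C
Reagents that add atoms: none
Why: Heterogeneous catalytic hydrogenation (with hydrogenolysis of both benzyl ethers) should deliver all four ring hydrogens from the catalyst-bound face of the flat furan, so the cis C3/C4 dimethyl relationship is set kinetically by syn addition, with both aryl groups also cis for the moment.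

Step 5
Reactants: 11 all-cis (2S,3R,4S,5R)-2,5-bis(4-hydroxy-3,5-dimethoxyphenyl)-3,4-dimethyltetrahydrofuran
Product: 13 fragransin B1 [(2S,3S,4R,5R)-2,5-bis(4-hydroxy-3,5-dimethoxyphenyl)-3,4-dimethyltetrahydrofuran; meso], via mono-epimer 12 (not isolated)
Conditions: TFA (0.5 equiv), CH2Cl2, 0 °C; NaHCO3
Reagents that add atoms: none
Why: Acid-catalysed epimerisation by reversible ionisation of each benzylic C–O bond to a 4-hydroxybenzyl cation and 5-exo reclosure should move each aryl group trans to its neighbouring methyl, the thermodynamically preferred arrangement among the 3,4-cis isomers, while C3 and C4 are not touched.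

**Compound list**

1 | 4-(benzyloxy)-3,5-dimethoxybenzaldehyde | COc1cc(C=O)cc(OC)c1OCc1ccccc1 | starting material
2 | (E)-2-bromobut-2-ene | C/C=C(\C)Br | starting material
3 | (Z)-but-2-en-2-yllithium | C/C=C(\C)[Li] | intermediate
4 | (E)-1-[4-(benzyloxy)-3,5-dimethoxyphenyl]-2-methylbut-2-en-1-ol (racemic) | C/C=C(\C)C(O)c1cc(OC)c(OCc2ccccc2)c(OC)c1 | intermediate
5 | (E)-1-[4-(benzyloxy)-3,5-dimethoxyphenyl]-2-methylbut-2-en-1-one | C/C=C(\C)C(=O)c1cc(OC)c(OCc2ccccc2)c(OC)c1 | intermediate
6 | (2E)-1-[4-(benzyloxy)-3,5-dimethoxyphenyl]-2-methylbut-2-en-1-one O-methyl oxime (both C=N isomers) | C/C=C(\C)C(=NOC)c1cc(OC)c(OCc2ccccc2)c(OC)c1 | intermediate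
7 | (2Z)-1,4-bis[4-(benzyloxy)-3,5-dimethoxyphenyl]-4-hydroxy-2,3-dimethylbut-2-en-1-one O-methyl oxime (racemic) | CON=C(c1cc(OC)c(OCc2ccccc2)c(OC)c1)/C(C)=C(/C)C(O)c1cc(OC)c(OCc2ccccc2)c(OC)c1 | intermediate
8 | 2,5-bis[4-(benzyloxy)-3,5-dimethoxyphenyl]-N-methoxy-3,4-dimethyl-2,5-dihydrofuran-2-amine (diastereomer mixture) | CONC1(c2cc(OC)c(OCc3ccccc3)c(OC)c2)OC(c2cc(OC)c(OCc3ccccc3)c(OC)c2)C(C)=C1C | intermediate
9 | 2,5-bis[4-(benzyloxy)-3,5-dimethoxyphenyl]-3,4-dimethylfuran | Cc1c(C)c(-c2cc(OC)c(OCc3ccccc3)c(OC)c2)oc1-c1cc(OC)c(OCc2ccccc2)c(OC)c1 | intermediate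
10 | 4,4'-(3,4-dimethylfuran-2,5-diyl)bis(2,6-dimethoxyphenol) | Cc1c(C)c(-c2cc(OC)c(O)c(OC)c2)oc1-c1cc(OC)c(O)c(OC)c1 | intermediate
11 | all-cis (2S,3R,4S,5R)-2,5-bis(4-hydroxy-3,5-dimethoxyphenyl)-3,4-dimethyltetrahydrofuran (meso) | COc1cc([C@H]2O[C@@H](c3cc(OC)c(O)c(OC)c3)[C@@H](C)[C@H]2C)cc(OC)c1O | intermediate
12 | rac-(2S,3R,4S,5S)-2,5-bis(4-hydroxy-3,5-dimethoxyphenyl)-3,4-dimethyltetrahydrofuran (one aryl cis, one aryl trans to the cis-dimethyl pair) | COc1cc([C@H]2O[C@H](c3cc(OC)c(O)c(OC)c3)[C@@H](C)[C@H]2C)cc(OC)c1O | intermediate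
13 | fragransin B1, (2S,3S,4R,5R)-2,5-bis(4-hydroxy-3,5-dimethoxyphenyl)-3,4-dimethyltetrahydrofuran (meso; aryls cis to each other, each trans to its neighbouring methyl) | COc1cc([C@H]2O[C@@H](c3cc(OC)c(O)c(OC)c3)[C@H](C)[C@@H]2C)cc(OC)c1O | target

**Step count.** Total: 5 steps. Longest linear sequence: 5 steps (1 → 4 → 6 → 9 → 11 → 13; compound 1 enters again in step 3).

**Steps most likely to fail**

Step 3. Cyclometalation may go to an aryl ortho C–H instead of the alkenyl C–H, or insertion into the electron-rich aldehyde may stay reversible and unproductive while released methoxyamine ties up catalyst and aldehyde. The fallback sets out from 1 and builds the furan by the classical diketone route. Addition of EtMgBr (THF, 0 °C) should give 1-[4-(benzyloxy)-3,5-dimethoxyphenyl]propan-1-ol F1. MnO2 (CH2Cl2) should oxidise it to 1-[4-(benzyloxy)-3,5-dimethoxyphenyl]propan-1-one F2. Oxidative enolate homocoupling (LDA, THF, −78 °C; then CuCl2, DMF) should give 1,4-bis[4-(benzyloxy)-3,5-dimethoxyphenyl]-2,3-dimethylbutane-1,4-dione F3 as a meso/racemic mixture, both of which converge. Paal–Knorr cyclodehydration (TsOH, toluene, reflux) comes back to the route at 9.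

Step 4. Hydrogenolysis of the benzylic ring C–O bonds may overtake ring saturation, or reduction may stall at a dihydrofuran because the ring alkenes are tetrasubstituted. The fallback sets out from 9 and sets the cis-dimethyl pair on an open chain instead. Oxidative ring opening (mCPBA, CH2Cl2, 0 °C) should give (Z)-1,4-bis[4-(benzyloxy)-3,5-dimethoxyphenyl]-2,3-dimethylbut-2-ene-1,4-dione F4. Mild syn hydrogenation of the activated alkene with debenzylation (H2 1 atm, 10% Pd/C, EtOAc) should give meso-1,4-bis(4-hydroxy-3,5-dimethoxyphenyl)-2,3-dimethylbutane-1,4-dione F5. NaBH4 (MeOH, 0 °C) should give (2R,3S)-1,4-bis(4-hydroxy-3,5-dimethoxyphenyl)-2,3-dimethylbutane-1,4-diol F6 as a mixture at the carbinol centres. Acid cyclodehydration under equilibrating conditions (TsOH cat., CH2Cl2) comes back to the route at 13.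

Step 5. The benzylic cations may be trapped irreversibly by the other aryl ring (Friedel–Crafts closure to an aryltetralin), or may lose the C3/C4 proton to a vinylphenol, which erases the cis-dimethyl relationship. The fallback sets out from 11 and epimerises at the ether stage, where no quinone methide tautomerisation is possible and a low-temperature Lewis acid can be used. Re-benzylation (BnBr, K2CO3, DMF) should give all-cis (2S,3R,4S,5R)-2,5-bis[4-(benzyloxy)-3,5-dimethoxyphenyl]-3,4-dimethyltetrahydrofuran F7. BF3·OEt2 (CH2Cl2, −20 °C) should epimerise it to (2S,3S,4R,5R)-2,5-bis[4-(benzyloxy)-3,5-dimethoxyphenyl]-3,4-dimethyltetrahydrofuran F8. Brief hydrogenolysis (H2 1 atm, 10% Pd/C, EtOAc) comes back to the route at 13.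

**Further compounds**

F1 | step 3 | 1-[4-(benzyloxy)-3,5-dimethoxyphenyl]propan-1-ol (racemic) | CCC(O)c1cc(OC)c(OCc2ccccc2)c(OC)c1
F2 | step 3 | 1-[4-(benzyloxy)-3,5-dimethoxyphenyl]propan-1-one | CCC(=O)c1cc(OC)c(OCc2ccccc2)c(OC)c1
F3 | step 3 | 1,4-bis[4-(benzyloxy)-3,5-dimethoxyphenyl]-2,3-dimethylbutane-1,4-dione (meso/racemic mixture) | CC(C(=O)c1cc(OC)c(OCc2ccccc2)c(OC)c1)C(C)C(=O)c1cc(OC)c(OCc2ccccc2)c(OC)c1
F4 | step 4 | (Z)-1,4-bis[4-(benzyloxy)-3,5-dimethoxyphenyl]-2,3-dimethylbut-2-ene-1,4-dione | O=C(c1cc(OC)c(OCc2ccccc2)c(OC)c1)/C(C)=C(/C)C(=O)c1cc(OC)c(OCc2ccccc2)c(OC)c1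
F5 | step 4 | meso-(2R,3S)-1,4-bis(4-hydroxy-3,5-dimethoxyphenyl)-2,3-dimethylbutane-1,4-dione | C[C@H](C(=O)c1cc(OC)c(O)c(OC)c1)[C@@H](C)C(=O)c1cc(OC)c(O)c(OC)c1
F6 | step 4 | (2R,3S)-1,4-bis(4-hydroxy-3,5-dimethoxyphenyl)-2,3-dimethylbutane-1,4-diol (mixture at the carbinol centres) | C[C@H](C(O)c1cc(OC)c(O)c(OC)c1)[C@@H](C)C(O)c1cc(OC)c(O)c(OC)c1
F7 | step 5 | all-cis (2S,3R,4S,5R)-2,5-bis[4-(benzyloxy)-3,5-dimethoxyphenyl]-3,4-dimethyltetrahydrofuran (meso) | COc1cc([C@H]2O[C@@H](c3cc(OC)c(OCc4ccccc4)c(OC)c3)[C@@H](C)[C@H]2C)cc(OC)c1OCc1ccccc1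
F8 | step 5 | (2S,3S,4R,5R)-2,5-bis[4-(benzyloxy)-3,5-dimethoxyphenyl]-3,4-dimethyltetrahydrofuran (meso) | COc1cc([C@H]2O[C@@H](c3cc(OC)c(OCc4ccccc4)c(OC)c3)[C@H](C)[C@@H]2C)cc(OC)c1OCc1ccccc1
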